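Count what is left, not what is made.

| setting | Monday's | Wednesday's | Saturday's | green | teal | violet |
|---|---|---|---|---|---|---|
| starting material | 0.050 M (fed, over 5.0 h) | 0.050 M (fed, over 5.0 h) | 0.025 M (fed, over 5.0 h) | 0.050 M (fed, over 5.0 h) | 0.050 M (fed, over 10 h) | 0.050 M (fed, over 20 h) |
| partner | 0.84 equiv | 1.3 equiv | 0.60 equiv | 0.600 equiv | 0.600 equiv | 0.600 equiv |
| protic impurity | 0.050 M | 0.050 M | 0.050 M | 0.0500 M | 0.0500 M | 0.0500 M |
| remark | run made earlier | run made earlier | run made earlier |  |  |  |
| time |  |  |  | 20 h | 20 h | 20 h |

| run | time / h | product / % |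
|---|---|---|
| Monday's | 2.50 | 0.7 |
| Monday's | 5.00 | 3.7 |
| Monday's | 8.00 | 9.3 |
| Monday's | 10.0 | 12.1 |
| Monday's | 12.0 | 14.9 |
| Monday's | 15.0 | 18.3 |
| Wednesday's | 2.50 | 0.8 |
| Wednesday's | 5.00 | 4.8 |
| Wednesday's | 8.00 | 13.1 |
| Wednesday's | 10.0 | 17.5 |
| Wednesday's | 12.0 | 21.2 |
| Wednesday's | 15.0 | 24.8 |
| Saturday's | 1.33 | 0.3 |
| Saturday's | 2.50 | 0 |
| Saturday's | 5.00 | 1.1 |
| Saturday's | 8.00 | 3.7 |
| Saturday's | 15.0 | 7.0 |

(readings scatter by 0.3 percentage points)

- "hardly changes" means that all values lie within two and a half points (for a concentration: within two and a half percent of the largest)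
- percentages count the whole charge, also what has not yet gone in

- amount of product at the end, in percent of the starting material charged for green, teal, violet, in this order
- how the row runs (falls all the way / rises, then falls / falls, then rises / rises all the way / hardly changes)

- We take Monday's readings at 5.00 h, 10.0 h and 15.0 h: the second gain is 0.738 of the first, and a gap that shrinks by a steady factor points to a ceiling of 35.8 %. Wednesday's same readings, with factor 0.575, point to 34.7 %, so we read one ceiling and assume it for the new flasks.
- The fraction left below that ceiling falls by 0.0607 h⁻¹ on Monday and 0.111 h⁻¹ on Wednesday, which rises roughly with partner concentration, as in a pseudo-first-order step. Scaled to green's 0.0300 M of partner, this gives 0.0434 h⁻¹, the clearing rate: the share per hour by which the fraction left falls.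
- Monday's reading at 5.00 h starts this clock at 3.20 h, which is 0.702 h past mid-feed.
- Saturday's flask looks like green in equivalents, yet it holds 0.0150 M of partner, so its clearing rate is half of green's. The rule gives Saturday 8.08 % at 15.0 h against the 7.0 % read, so we expect the rule to run high on the new flasks as well.
- For green, the fraction left at 20 h is 0.483, which gives 18.5 %. Teal's clock starts 2.50 h later and violet's 7.50 h later, giving 16.5 % and 11.9 %.
- The forecast gives 17 %, 15 % and 10.5 %, lower than our row, and the same shape, falls all the way, holding that “slow dosing changes selectivity little”.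
- The flasks give 16.7 %, 15.0 % and 10.3 %: falls all the way.

    starting material ⇌ intermediate A (K = 26.6, k = 0.0209 h⁻¹)
    starting material ⇌ intermediate B (K = 13.0, k = 0.375 h⁻¹)
    partner + intermediate B → product (k = 1.33 M⁻¹ h⁻¹)
    intermediate A ⇌ intermediate B (k = 0.0144 h⁻¹)
    starting material + protic impurity → quenched substrate (k = 8.31 M⁻¹ h⁻¹)

Green's 16.7 % leaves 0.533 of our ceiling unmade, and carrying that fraction through violet's later clock at 0.0434 h⁻¹ gives 9.37 % for violet, which holds 10.3 %. The change from green to violet is −6.3 percentage points as the flasks stand, and a part of it stands on the reaction of starting material to intermediate B, both ways: in the same pair of flasks with that reaction taken away, the change is −0.2 points.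

The earlier runs and the new flask are simulated on assumed constants; scatter was added.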